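In a one-step world, where exchange of spent carrier with salt is the sole slow step, the rate follows c(salt) and the order in salt is 1. At the other end the carrier rests as fresh carrier (the resting state), more salt converts nothing further, and the order is 0.

all flasks: substrate 0.080 M; spent carrier 16 mM
- south-west: salt in the second phase 0.22 M; run made earlier
- east: salt in the second phase 0.35 M; run made earlier
- flask: salt in the second phase 0.160 M; volume of the second phase over the first 1.0

| run | time / d | target / % |
|---|---|---|
| south-west | 5.00 | 66.1 |
| south-west | 10.0 | 68.2 |
| south-west | 15.0 | 68.9 |
| south-west | 20.0 | 69.4 |
| east | 5.00 | 69.1 |
| east | 10.0 | 69.7 |
| east | 15.0 | 70.3 |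
| east | 20.0 | 69.9 |

(readings scatter by 0.5 percentage points)

- apparent order in spent carrier when 10% of the substrate are converted (percent change of the rate of making target for one percent more spent carrier charged)
- apparent order in salt in the second phase when 10% of the substrate are converted (percent change of the rate of making target for one percent more salt in the second phase charged)

- charges count per volume of the first phase; a concentration in a rate is the amount of a species over the volume of its own phase; every rate counts per litre of the first phase
- the earlier runs hold the two phases in the same ratio of volumes as the flask asked about
- no earlier run changes the charge of spent carrier; that part of a forecast is a guess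

I join the ends by assuming a fast exchange with constant K, holding c(spent salt) fixed. The share of carrier left spent is then the order in salt:

order = 1 / (1 + K·ρ), with ρ = c(salt)/c(spent salt)

For this flask at the look, with equal phase volumes, spent salt is at most the carrier plus the substrate converted:

c(spent salt) ≤ 24.0 mM, so ρ ≥ 5.67

This floor on the salt ratio puts the order below 0.5 for any K above 0.176. From south-west to east, salt rises 1.59-fold, and the last reading moves 0.5 percentage points, about the scatter of 0.5 points, though the 5.00 d readings move 3 points. The runs do not pin K, but I read the effect as mild and commit to an order in salt below 0.5.

The forecast says 0.8 for spent carrier and 0.4 for salt, with “a small, poorly fixed K, roughly 0.1, within 0.03–1”.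

The flask gives 0.86 for spent carrier and 0.18 for salt.

    spent carrier + salt in the second phase ⇌ fresh carrier + spent salt in the second phase (K = 0.569, k = 0.00878 M⁻¹ s⁻¹)
    substrate + fresh carrier → target + spent carrier (k = 6.50 × 10⁻⁴ M⁻¹ s⁻¹)
    2 substrate → self-condensation product (k = 5.07 × 10⁻⁵ M⁻¹ s⁻¹)

At 0.481 d, fresh carrier is made at 0.890 of the rate at which it is used, close to balance. With the true K, the floor gives 0.237, above the flask's order, as a floor on ρ must. For the south-west run, ρ is at least 8.17, which under the same fast exchange gives an order of at most 0.177.

The earlier runs and the new flask are simulated for an exercise; the scatter is artificial.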